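Abbreviations: TBS = tert-butyldimethylsilyl, TMS = trimethylsilyl, prenyl = 3-methylbut-2-enyl. Flavonoid numbering (O1, C2 to C8a, C1' to C6') is used for all intermediates.

## Analysis of the target

Cathayanon I (21) is a 3-hydroxyflavanone: a 5,7-dihydroxychroman-4-one (rings A and C) that carries at C2 a 2',4'-dihydroxyphenyl ring B with prenyl groups at C3' and C5'. The only stereocentres are C2 and C3, both R; the aryl group at C2 and the hydroxyl at C3 are trans, the diequatorial and thermodynamically preferred arrangement on the half-chair ring C. C2 is a benzylic aryl-ether carbon β to the C4 ketone, so base can open ring C to a 2'-hydroxychalcone-type enone and scramble C2, and C3 is an enolisable α-hydroxy ketone centre that is easily dehydrogenated to the flavonol. The two trisubstituted alkenes exclude hydrogenolysis and strong acids or electrophiles, all the more because each prenyl group sits ortho to a phenol and would close to a chroman under protic acid. Five free hydroxyl groups on two very electron-rich rings add sensitivity to oxidants. The difficulty is therefore to set two adjacent stereocentres in absolute terms on a ring that epimerises easily, with a fully substituted ring B already in place and with only mild deprotection at the end. The feature used is the polarity pattern of ring C: C2 is at the aldehyde oxidation level and is flanked by O1 and the donor-substituted ring B, so it can be an oxocarbenium carbon, whereas C3 is the α-carbon of the C4 ketone and can be an enol carbon; joining C2 to C3 closes ring C and creates both stereocentres in one event.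

## Retrosynthetic reasoning

**21 from 20 (five O–Si bonds).** All five hydroxyl groups are carried as TBS ethers. Silyl ethers tolerate the amide base, the organozinc reagent and the silylium Lewis acid used later, whereas acetal-type groups would ionise in the key step and benzyl ethers could not be removed beside the prenyl alkenes. The forward step only has to cleave Si–O bonds with fluoride without opening ring C.

**20 from 18 through cation 19 (C2–C3 bond).** Cutting C2–C3 leaves an oxocarbenium carbon at C2 and an enol silane carbon at C3, both held on ring A. A cut at O1–C2 (oxa-Michael closure) would leave C3 uncontrolled and C2 under thermodynamic control only; a cut at C4–C4a would need a harsh acylation of a hindered arene. The chosen cut creates both stereocentres together from a precursor whose only stereogenic element, the acetal carbon, is erased on ionisation. The forward reaction must ionise the acetal of 18 on the methoxy side, close ring C through a chair-like transition state, and let a chiral counter-anion choose the face of 19.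

**18 from 16 (enol O–Si bond).** The enol silane is made from the ketone at the last moment because it is the most labile group of the sequence. The forward step has to give the Z geometry, which an aryl ketone with an α-silyloxy group should deliver on kinetic deprotonation.

**16 from 13 and 6 (C2–O1 bond).** The oxygen bridge is disconnected at the acetal carbon, so the two aromatic halves are joined by a simple O-alkylation before any carbon–carbon bond is made. Acetal 13 is activated as the α-chloro ether 14 and phenol 6 as its phenoxide 15. The cut is convergent and divides the molecule into two halves of similar size.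

**6 from 1 (ω-C–O bond and three O–Si bonds).** The ω-oxygen is introduced by oxidising the enol silane 3 of the methyl ketone (via 4 to 5). The three phenols of 1 are told apart by the hydrogen bond to the ketone, which leaves one ortho hydroxyl free in 2 and again in 6.

**13 from 7 and 11 (two aryl–prenyl bonds).** C3' and C5' are the carbons of 7 that are ortho or para to both hydroxyl groups, so electrophilic bromination (8) marks exactly the positions that must carry the prenyl groups. After silylation (9) and acetal formation (10), both C–Br bonds are exchanged for prenyl groups by palladium-catalysed coupling with the zinc reagent 12 made from 11. The dimethyl acetal protects the aldehyde from 12 and is at the same time the handle for 14.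

## Alternatives that were turned down

**Alternative 1:** This plan disconnects the two aryl–prenyl bonds (C3'–C1'' and C5'–C1'') at the very end.
- Key step: the 2',4'-bis(1,1-dimethylallyl) ether of a 7-O-silylated 2',4'-dihydroxyflavanonol, A2, is heated in a high-boiling amine. Each tertiary allyl group moves from oxygen to the neighbouring ring carbon by a [3,3] shift with allylic transposition, which should give 7-O-(triisopropylsilyl) Cathayanon I, A1.
- For it: the aromatic Claisen rearrangement is well known, the linear prenyl group follows from the pericyclic geometry, and no organometallic step is needed. On precedent for the key step this plan is stronger than the chosen one.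
- Against it:
  - The rearrangement needs roughly 180–200 °C on the finished flavanonol, the very ring that opens to the chalcone (loss of C2) and dehydrogenates to the flavonol.
  - Convergence on C3' and C5' is not assured. The 2'-ether has only C3' as a free ortho position, while the 4'-ether can go to C3' or C5'. If the 4'-group takes C3' first, the 2'-group can reach C5' only by a second shift, which delivers it through its tertiary carbon as a 1,1-dimethylallyl group.
  - The new ortho-prenyl phenols can cyclise at that temperature.
  - The stereochemical problem is only moved, because the enantiopure core of A2 still has to be made and selectively protected.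
- Comparison: the chosen route places both prenyl groups at halogen-marked positions at room temperature before any stereocentre exists and never heats the flavanonol. It pays for this with a key step that has no direct precedent.

**Alternative 2:** This plan disconnects C4a–C8a, that is, ring A itself.
- Key step: the 3,5,7-triketo ester A4, whose chain ends in the acetonide-protected diol and the complete ring B, is folded by a magnesium alkoxide. The methylene carbon next to the diol-bearing ketone (the later C4a) attacks the ester carbon (the later C8a), and enolisation gives the phloroglucinol-type ketone A3.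
- For it: cyclisation of polyketo esters to acylphloroglucinols follows the biosynthesis and has laboratory precedent. Both stereocentres would come from a reagent-controlled dihydroxylation and be carried as a robust acetonide, so on reliability of absolute configuration this plan is stronger than the chosen one.
- Against it:
  - The key step is spent on an aromatic ring that can be bought complete (1 already is ring A with its three oxygens).
  - The triketo ester has competing modes of closure (aldol to a resorcylate, lactonisation to a pyrone).
  - The acetonide carbon next to the chain is α to a β-dicarbonyl unit and is likely to epimerise under the alkoxide.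
  - A dihydroxylation would have to avoid two more electron-rich prenyl alkenes.
  - A3 is not the end. As drawn, its benzylic centre has the configuration opposite to C2 of 21 (trans-dioxolane of the syn-diol), so ring C would still have to be closed with inversion at an ionisation-prone benzylic carbon. The methoxymethyl ethers would then have to be cleaved with acid beside two prenyl groups.
- Comparison: the chosen route builds no ring that can be bought, and it closes ring C and sets C2 and C3 in one step.

**Alternative 3:** This plan disconnects O1–C2 and C3–C4 in one cycloaddition.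
- Key step: a chiral phosphoric acid ionises the dimethyl acetal A6 of the ring A salicylaldehyde to an ortho-quinone methide with a methoxy group on the exocyclic carbon. This adds across the E-vinylsilane A7 of ring B to give the 3-silyl-4-methoxyflavan A5.
- For it: two bonds and ring C are formed convergently, and the E geometry of the alkene is translated into 2,3-trans. The silyl group polarises the alkene in the right sense: the electrophilic carbon attacks the silicon-bearing carbon and leaves a benzylic, β-silyl-stabilised cation for the phenol oxygen. Acid-catalysed cycloadditions of ortho-quinone methides with styrenes under chiral phosphate control are known, so in convergency (two bonds against one) and in precedent this plan is at least equal to the chosen one.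
- Against it:
  - The β-silyl cation can lose silicon instead of closing the ring, which is the normal fate of vinylsilanes with electrophiles.
  - The methoxymethyl ethers are acetals and compete for the acid.
  - The product is two oxidation-level corrections away from 21. The C–Si bond must be oxidised to C–OH in the presence of two alkenes, and the C4 methyl ether must be turned into the ketone by way of an acid-labile flavan-3,4-diol derivative.
  - Four methoxymethyl groups must finally be removed with acid beside the prenyl groups.
- Comparison: the chosen route reaches ring C at the correct oxidation level at C3 and C4, so that only silyl groups remain to be removed.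

Key step: step 11

Remark (assumption): which antipode of the imidodiphosphorimidate catalyst leads to the 2R,3R series cannot be deduced from first principles. Step 11 is written for the antipode that does, to be identified in a small test with both; the aryl groups of the catalyst are likewise to be chosen by screening.

## Route

Step 1
Reactants: 1 2,4,6-trihydroxyacetophenone
Product: 2 1-[2,4-bis(tert-butyldimethylsilyloxy)-6-hydroxyphenyl]ethanone
Conditions: TBSCl (2.1 equiv), imidazole, CH2Cl2/DMF, 0 °C → rt
Reagents that add atoms: tert-butyldimethylsilyl chloride (TBSCl), CC(C)(C)[Si](C)(C)Cl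
Why: Silylation of phenols; the para and one ortho hydroxyl react, whereas the remaining ortho hydroxyl is held in a strong hydrogen bond to the ketone and is flanked by it, so two equivalents should stop at the bis-ether.

Step 2
Reactants: 2 1-[2,4-bis(tert-butyldimethylsilyloxy)-6-hydroxyphenyl]ethanone
Product: 3 1-[2,4-bis(tert-butyldimethylsilyloxy)-6-(trimethylsilyloxy)phenyl]-1-(trimethylsilyloxy)ethene
Conditions: TMSOTf (2.3 equiv), Et3N, CH2Cl2, 0 °C; pentane, filtration
Reagents that add atoms: trimethylsilyl trifluoromethanesulfonate (TMSOTf), C[Si](C)(C)OS(=O)(=O)C(F)(F)F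
Why: Soft enolisation of a methyl ketone with a silyl triflate and an amine; the free phenol is capped as its TMS ether in the same operation, which keeps it out of the oxidation that follows.

Step 3
Reactants: 3 1-[2,4-bis(tert-butyldimethylsilyloxy)-6-(trimethylsilyloxy)phenyl]-1-(trimethylsilyloxy)ethene
Product: 5 1-[2,4-bis(tert-butyldimethylsilyloxy)-6-hydroxyphenyl]-2-hydroxyethanone, via trimethylsilyloxy epoxide 4 (not isolated)
Conditions: dimethyldioxirane, acetone/CH2Cl2, −40 °C; then aq. citric acid, THF, 0 °C
Reagents that add atoms: dimethyldioxirane, CC1(C)OO1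
Why: Rubottom oxidation: the dioxirane should epoxidise the electron-rich enol silane much faster than it attacks the arene. Dilute acid then opens epoxide 4 to the α-hydroxy ketone and cleaves the labile aryl TMS ether while the TBS ethers stay.

Step 4
Reactants: 5 1-[2,4-bis(tert-butyldimethylsilyloxy)-6-hydroxyphenyl]-2-hydroxyethanone
Product: 6 1-[2,4-bis(tert-butyldimethylsilyloxy)-6-hydroxyphenyl]-2-(tert-butyldimethylsilyloxy)ethanone
Conditions: TBSCl (1.05 equiv), imidazole, CH2Cl2, −20 → 0 °C
Reagents that add atoms: tert-butyldimethylsilyl chloride (TBSCl), CC(C)(C)[Si](C)(C)Cl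
Why: Chemoselective silylation: the unhindered primary alcohol should react well before the phenol, which is deactivated by its hydrogen bond to the ketone exactly as in step 1.

Step 5
Reactants: 7 2,4-dihydroxybenzaldehyde
Product: 8 3,5-dibromo-2,4-dihydroxybenzaldehyde
Conditions: Br2 (2.05 equiv), AcOH, rt
Reagents that add atoms: bromine, BrBr
Why: Electrophilic aromatic bromination; C3 and C5 are each ortho or para to both hydroxyl groups, whereas C6 is meta to both, so the two bromine atoms mark exactly the carbons that are to carry the prenyl groups.

Step 6
Reactants: 8 3,5-dibromo-2,4-dihydroxybenzaldehyde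
Product: 9 3,5-dibromo-2,4-bis(tert-butyldimethylsilyloxy)benzaldehyde
Conditions: TBSOTf (2.4 equiv), 2,6-lutidine, CH2Cl2, 0 °C → rt
Reagents that add atoms: tert-butyldimethylsilyl trifluoromethanesulfonate (TBSOTf), CC(C)(C)[Si](C)(C)OS(=O)(=O)C(F)(F)F
Why: Silylation of hindered, acidic phenols with a silyl triflate and a hindered pyridine base; the aldehyde has no α-hydrogen and is not affected.

Step 7
Reactants: 9 3,5-dibromo-2,4-bis(tert-butyldimethylsilyloxy)benzaldehyde
Product: 10 3,5-dibromo-2,4-bis(tert-butyldimethylsilyloxy)benzaldehyde dimethyl acetal
Conditions: MeOSiMe3 (2.5 equiv), TMSOTf (1 mol%), CH2Cl2, −78 → −20 °C; pyridine quench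
Reagents that add atoms: methoxytrimethylsilane, CO[Si](C)(C)C
Why: Aprotic acetalisation of an aldehyde with an alkoxysilane and catalytic silyl triflate at low temperature, which spares the aryl silyl ethers. The acetal masks the aldehyde against the allylzinc reagent of step 8 and is the handle for step 9.

Step 8
Reactants: 10 3,5-dibromo-2,4-bis(tert-butyldimethylsilyloxy)benzaldehyde dimethyl acetal; 11 prenyl bromide (1-bromo-3-methylbut-2-ene)
Product: 13 2,4-bis(tert-butyldimethylsilyloxy)-3,5-diprenylbenzaldehyde dimethyl acetal, via prenylzinc bromide 12 (not isolated)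
Conditions: 11 (3 equiv), Zn, LiCl, THF, 0 °C; then 10, Pd(OAc)2 (4 mol%), CPhos (8 mol%), THF, rt
Reagents that add atoms: none
Why: Negishi cross-coupling of an allylzinc halide with an aryl bromide; with the biaryl phosphine CPhos, reductive elimination should occur at the unsubstituted allyl terminus, so that the linear prenyl group and not the 1,1-dimethylallyl isomer is attached at both positions. Silyl ethers and the acetal are inert to the organozinc reagent in THF.

Step 9
Reactants: 13 2,4-bis(tert-butyldimethylsilyloxy)-3,5-diprenylbenzaldehyde dimethyl acetal; 6 1-[2,4-bis(tert-butyldimethylsilyloxy)-6-hydroxyphenyl]-2-(tert-butyldimethylsilyloxy)ethanone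
Product: 16 1-[2-{[2,4-bis(tert-butyldimethylsilyloxy)-3,5-diprenylphenyl](methoxy)methoxy}-4,6-bis(tert-butyldimethylsilyloxy)phenyl]-2-(tert-butyldimethylsilyloxy)ethanone (mixed O-aryl O-methyl acetal; racemic at the acetal carbon), via α-chloro ether 14 (not isolated), via potassium phenoxide 15 (not isolated)
Conditions: 13 (1.15 equiv), AcCl (1.1 equiv), ZnBr2 (0.1 mol%), CH2Cl2, −20 °C; separately 6, KN(SiMe3)2 (1.0 equiv), THF, −78 °C; combine, −78 → 0 °C; aq. NaHCO3; Et3N-deactivated silica
Reagents that add atoms: none
Why: Acetal–acyl chloride exchange gives the α-chloro ether 14, and phenoxide 15 displaces chloride at this hard, oxocarbenium-like carbon on oxygen (Williamson-type acetal formation, as in the alkoxymethylation of phenols). One equivalent of base removes only the phenol proton, which is far more acidic than the ketone α-CH2.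

Step 10
Reactants: 16 1-[2-{[2,4-bis(tert-butyldimethylsilyloxy)-3,5-diprenylphenyl](methoxy)methoxy}-4,6-bis(tert-butyldimethylsilyloxy)phenyl]-2-(tert-butyldimethylsilyloxy)ethanone
Product: 18 (Z)-2-(tert-butyldimethylsilyloxy)-1-(trimethylsilyloxy)ethene carrying at C1 the 2-{[2,4-bis(tert-butyldimethylsilyloxy)-3,5-diprenylphenyl](methoxy)methoxy}-4,6-bis(tert-butyldimethylsilyloxy)phenyl group (Z-enol silane of 16; racemic at the acetal carbon), via potassium Z-enolate 17 (not isolated)
Conditions: KN(SiMe3)2 (1.15 equiv), THF, −78 °C; Me3SiCl (1.5 equiv), Et3N, −78 → −20 °C; pentane, filtration; used without chromatography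
Reagents that add atoms: trimethylsilyl chloride, C[Si](C)(C)Cl
Why: Kinetic deprotonation of the aryl ketone and O-silylation of the potassium enolate; the Z enolate 17 should form because in the E isomer the silyloxy group would clash with the ortho-disubstituted aryl ring (A-1,3 strain) and because potassium can bridge the two oxygens. The acetal has no acidic hydrogen and the aryl silyl ethers resist the amide base at −78 °C.

Step 11
Reactants: 18 Z-enol silane of 16
Product: 20 (2R,3R)-3,5,7-tris(tert-butyldimethylsilyloxy)-2-[2,4-bis(tert-butyldimethylsilyloxy)-3,5-diprenylphenyl]chroman-4-one (penta-O-TBS Cathayanon I), via oxocarbenium ion 19 (not isolated)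
Conditions: chiral imidodiphosphorimidate acid (two 3,3'-diaryl-BINOL phosphorus units bridged by NH, each P carrying =N–SO2CF3; 5 mol%), methallyl-SiMe3 (10 mol%), toluene, rt, 15 min; then 18 (0.02 M), −78 → −40 °C; Et3N quench
Reagents that add atoms: none
Why: Proposed new method: the pre-silylated catalyst should transfer Me3Si+ to the methoxy oxygen of 18, the more basic and less hindered of the two acetal oxygens, and loss of MeOSiMe3 should leave the E-configured oxocarbenium ion 19, stabilised by O1 and by the 2,4-disilyloxyaryl ring and paired with the chiral anion; C3 of the Z-enol silane then adds to C2, and the silyloxycarbenium ion formed at C4 returns its Me3Si group to the anion or to the next molecule of 18, which closes the cycle. The closest known reaction types are chiral-anion-controlled Mukaiyama additions of enol silanes and silyl ketene acetals to acetal-derived oxocarbenium and benzopyrylium ions, and the Petasis–Ferrier rearrangement, in which an enol and an oxocarbenium ion held in one molecule combine to a tetrahydropyran-4-one; an enantioselective intramolecular version that closes a chroman-4-one is not known. Ring C is closed in a 6-(enolendo)-endo-trig mode, both reacting double bonds lying inside the forming ring. C2 is set by the anion, which has to distinguish the two faces of the planar cation; the racemic acetal centre of 18 is erased on ionisation, so the step is stereoconvergent. C3 follows from C2: in the half-chair transition state with a staggered forming bond, the ring B substituent (anti to C8a in the E-oxocarbenium ion) and the silyloxy group (anti to C4a in the Z-enol silane) both come out equatorial, which is the 2,3-trans arrangement. The step needs the methoxy and not the aryloxy group to leave, a productive C-attack, and no protonation of the prenyl alkenes: the first rests on oxygen basicity and low temperature, the second on the fact that O-attack would only give a 1,3-benzodioxin enol acetal that re-ionises under the conditions, and the third on pre-silylating the catalyst so that no free acid is present. Ring closure by the prenyl alkenes is ruled out because they sit meta to the cationic carbon.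

Step 12
Reactants: 20 (2R,3R)-penta-O-TBS Cathayanon I
Product: 21 Cathayanon I, (2R,3R)-2-(2,4-dihydroxy-3,5-diprenylphenyl)-3,5,7-trihydroxychroman-4-one
Conditions: HF·pyridine, pyridine, THF, 0 °C → rt
Reagents that add atoms: none
Why: Fluoride-mediated cleavage of the four aryl silyl ethers and the secondary alkyl silyl ether; buffering with pyridine should keep the medium too weakly acidic to protonate the prenyl alkenes and too weakly basic to open ring C, so C2 and C3 should stay as set in step 11.

## Compound list

1 | 2,4,6-trihydroxyacetophenone | CC(=O)c1c(O)cc(O)cc1O | starting material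
2 | 1-[2,4-bis(tert-butyldimethylsilyloxy)-6-hydroxyphenyl]ethanone | CC(=O)c1c(O)cc(O[Si](C)(C)C(C)(C)C)cc1O[Si](C)(C)C(C)(C)C | intermediate
3 | 1-[2,4-bis(tert-butyldimethylsilyloxy)-6-(trimethylsilyloxy)phenyl]-1-(trimethylsilyloxy)ethene | C=C(O[Si](C)(C)C)c1c(O[Si](C)(C)C)cc(O[Si](C)(C)C(C)(C)C)cc1O[Si](C)(C)C(C)(C)C | intermediate
4 | 2-[2,4-bis(tert-butyldimethylsilyloxy)-6-(trimethylsilyloxy)phenyl]-2-(trimethylsilyloxy)oxirane (racemic; not isolated) | C[Si](C)(C)OC1(CO1)c1c(O[Si](C)(C)C)cc(O[Si](C)(C)C(C)(C)C)cc1O[Si](C)(C)C(C)(C)C | intermediate
5 | 1-[2,4-bis(tert-butyldimethylsilyloxy)-6-hydroxyphenyl]-2-hydroxyethanone | OCC(=O)c1c(O)cc(O[Si](C)(C)C(C)(C)C)cc1O[Si](C)(C)C(C)(C)C | intermediate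
6 | 1-[2,4-bis(tert-butyldimethylsilyloxy)-6-hydroxyphenyl]-2-(tert-butyldimethylsilyloxy)ethanone | CC(C)(C)[Si](C)(C)OCC(=O)c1c(O)cc(O[Si](C)(C)C(C)(C)C)cc1O[Si](C)(C)C(C)(C)C | intermediate
7 | 2,4-dihydroxybenzaldehyde | O=Cc1ccc(O)cc1O | starting material
8 | 3,5-dibromo-2,4-dihydroxybenzaldehyde | O=Cc1cc(Br)c(O)c(Br)c1O | intermediate
9 | 3,5-dibromo-2,4-bis(tert-butyldimethylsilyloxy)benzaldehyde | O=Cc1cc(Br)c(O[Si](C)(C)C(C)(C)C)c(Br)c1O[Si](C)(C)C(C)(C)C | intermediate
10 | 3,5-dibromo-2,4-bis(tert-butyldimethylsilyloxy)benzaldehyde dimethyl acetal | COC(OC)c1cc(Br)c(O[Si](C)(C)C(C)(C)C)c(Br)c1O[Si](C)(C)C(C)(C)C | intermediate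
11 | prenyl bromide (1-bromo-3-methylbut-2-ene) | CC(C)=CCBr | starting material
12 | prenylzinc bromide (not isolated) | CC(C)=CC[Zn]Br | intermediate
13 | 2,4-bis(tert-butyldimethylsilyloxy)-3,5-diprenylbenzaldehyde dimethyl acetal | COC(OC)c1cc(CC=C(C)C)c(O[Si](C)(C)C(C)(C)C)c(CC=C(C)C)c1O[Si](C)(C)C(C)(C)C | intermediate
14 | 1-[chloro(methoxy)methyl]-2,4-bis(tert-butyldimethylsilyloxy)-3,5-diprenylbenzene (α-chloro ether; racemic; not isolated) | COC(Cl)c1cc(CC=C(C)C)c(O[Si](C)(C)C(C)(C)C)c(CC=C(C)C)c1O[Si](C)(C)C(C)(C)C | intermediate
15 | potassium phenoxide of 6 (not isolated) | [K+].[O-]c1cc(O[Si](C)(C)C(C)(C)C)cc(O[Si](C)(C)C(C)(C)C)c1C(=O)CO[Si](C)(C)C(C)(C)C | intermediate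
16 | 1-[2-{[2,4-bis(tert-butyldimethylsilyloxy)-3,5-diprenylphenyl](methoxy)methoxy}-4,6-bis(tert-butyldimethylsilyloxy)phenyl]-2-(tert-butyldimethylsilyloxy)ethanone (racemic at the acetal carbon) | CC(C)=CCc1cc(C(OC)Oc2cc(O[Si](C)(C)C(C)(C)C)cc(O[Si](C)(C)C(C)(C)C)c2C(=O)CO[Si](C)(C)C(C)(C)C)c(O[Si](C)(C)C(C)(C)C)c(CC=C(C)C)c1O[Si](C)(C)C(C)(C)C | intermediate
17 | potassium Z-enolate of 16 (not isolated) | [K+].CC(C)=CCc1cc(C(OC)Oc2cc(O[Si](C)(C)C(C)(C)C)cc(O[Si](C)(C)C(C)(C)C)c2/C([O-])=C/O[Si](C)(C)C(C)(C)C)c(O[Si](C)(C)C(C)(C)C)c(CC=C(C)C)c1O[Si](C)(C)C(C)(C)C | intermediate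
18 | Z-enol silane of 16: (Z)-2-(tert-butyldimethylsilyloxy)-1-(trimethylsilyloxy)ethene with the acetal-bearing ring A aryl group at C1 (racemic at the acetal carbon) | CC(C)=CCc1cc(C(OC)Oc2cc(O[Si](C)(C)C(C)(C)C)cc(O[Si](C)(C)C(C)(C)C)c2/C(O[Si](C)(C)C)=C/O[Si](C)(C)C(C)(C)C)c(O[Si](C)(C)C(C)(C)C)c(CC=C(C)C)c1O[Si](C)(C)C(C)(C)C | intermediate
19 | E-oxocarbenium ion spanning O1 and C2, with the Z-enol silane on ring A (cation of the ion pair with the chiral anion; not isolated) | CC(C)=CCc1cc(/C=[O+]/c2cc(O[Si](C)(C)C(C)(C)C)cc(O[Si](C)(C)C(C)(C)C)c2/C(O[Si](C)(C)C)=C/O[Si](C)(C)C(C)(C)C)c(O[Si](C)(C)C(C)(C)C)c(CC=C(C)C)c1O[Si](C)(C)C(C)(C)C | intermediate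
20 | (2R,3R)-penta-O-(tert-butyldimethylsilyl) Cathayanon I | CC(C)=CCc1cc([C@H]2Oc3cc(O[Si](C)(C)C(C)(C)C)cc(O[Si](C)(C)C(C)(C)C)c3C(=O)[C@@H]2O[Si](C)(C)C(C)(C)C)c(O[Si](C)(C)C(C)(C)C)c(CC=C(C)C)c1O[Si](C)(C)C(C)(C)C | intermediate
21 | Cathayanon I, (2R,3R) | CC(C)=CCc1cc([C@H]2Oc3cc(O)cc(O)c3C(=O)[C@@H]2O)c(O)c(CC=C(C)C)c1O | target

## Step count and least certain steps

Total: 12 steps. Longest linear sequence: 8 steps (steps 5–12 from 7; equally steps 1–4 and 9–12 from 1).

**Step 11 (key step, proposed new method).**
- Three processes may go wrong.
  - Ionisation may occur on the wrong side of the acetal: the silylated aryloxy group of ring A is the better nucleofuge, and its departure cuts the tether, so the halves would recombine only intermolecularly to open-chain aldol-type material.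
  - Facial discrimination may be weak, because the closure is intramolecular and the anion has to control the conformation of a large, strongly delocalised cation.
  - Traces of free acid may cause proton-mediated loss of the enol silane.
- Fallback (known chemistry; sets out from 13 and 2, returns at 21): the stereocentres are set by reagent-controlled nucleophilic epoxidation of a chalcone, and ring C is closed by the known cyclisation of 2'-hydroxychalcone epoxides. Acetal 13 is hydrolysed (wet silica, catalytic oxalic acid, CH2Cl2) to 2,4-bis(tert-butyldimethylsilyloxy)-3,5-diprenylbenzaldehyde F1. Ketone 2 is silylated at the remaining phenol (TBSOTf, 2,6-lutidine) to 2,4,6-tris(tert-butyldimethylsilyloxy)acetophenone F2. The lithium enolate of F2 (LiN(SiMe3)2, THF, −78 °C) is added to F1 to give the racemic aldol F3, which is dehydrated (Burgess reagent, toluene, 50 °C) to the E-chalcone F4. Asymmetric epoxidation (tert-butyl hydroperoxide, La(O-iPr)3, BINOL, Ph3As=O, 4 Å molecular sieves, THF; the BINOL antipode that gives the αR,βS series) should give the trans-epoxide F5. Buffered HF·pyridine then removes the five silyl groups, and the freed 2'-phenol should open the epoxide at the benzylic carbon with inversion, in a 6-endo closure, to give 21 directly.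

**Step 9.**
- The α-chloro ether 14 from so electron-rich an aldehyde may ionise to an ion pair whose chloride attacks silicon at the para silyloxy group (loss of a silyl chloride towards a quinone methide). The hydrogen-bond-stabilised, hindered phenoxide may react sluggishly or at ring carbon. Acetal 16 may re-ionise on silica.
- Fallback (sets out from 13 and 6, returns at 16): 13 is treated with TMSOTf and 2,2'-bipyridyl (CH2Cl2, 0 °C), which should convert it into the N-(α-methoxybenzyl)bipyridinium triflate F6, a salt with a non-nucleophilic counter-ion. Addition of phenol 6 and iPr2NEt then displaces the bipyridyl to give 16 (mixed-acetal formation through a pyridinium-type salt).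

**Step 10.**
- The TBS group may migrate from the ω-oxygen to the enolate oxygen in 17, the Z geometry may erode, and 18 may hydrolyse or ionise during isolation. It contains a TMS enol ether and a very labile acetal and cannot be chromatographed.
- Fallback (sets out from 16, returns at 20): the enolate 17 is trapped with TBSCl (THF/DMPU, −78 → 0 °C) instead, which should give the more robust all-TBS Z-enediol bis-silyl ether F7, purifiable on deactivated silica. F7 is then submitted to the conditions of step 11 and should give 20 with a slower silyl transfer in the turnover step.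

**Step 8.**
- Coupling may stay incomplete at the C3 bromide, which is flanked by two bulky silyloxy groups, leaving mono-coupled or reduced material. Part of the allyl unit may be transferred through its tertiary terminus.
- Fallback (sets out from 10, returns at 13): both bromides are exchanged for unsubstituted allyl groups, which have no regiochemical ambiguity, by Stille coupling (allyltributylstannane, Pd(PPh3)4, toluene, 100 °C) to give the 3,5-diallyl acetal F8. Cross-metathesis with 2-methyl-2-butene (second-generation Grubbs catalyst, (H2IMes)(PCy3)Cl2Ru=CHPh, CH2Cl2, 40 °C) then converts both allyl groups into prenyl groups.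

**Step 12.**
- Ring C may open at the β-aryloxy ketone once phenoxides are set free under basic fluoride, which would epimerise C2. An ortho phenol may add to a prenyl double bond if the medium becomes too acidic. The hindered C3 silyl ether may cleave slowly.
- Fallback (sets out from 20, returns at 21): the deprotection is staged. KHF2 in MeOH at rt should cleave only the four aryl silyl ethers and give 3-O-(tert-butyldimethylsilyl) Cathayanon I F9. The remaining secondary silyl ether is then removed under weakly acidic fluoride conditions (Et3N·3HF, MeCN, rt → 40 °C), so the free polyphenol is never exposed to basic fluoride.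

## Further compounds

F1 | step 11 | 2,4-bis(tert-butyldimethylsilyloxy)-3,5-diprenylbenzaldehyde | O=Cc1cc(CC=C(C)C)c(O[Si](C)(C)C(C)(C)C)c(CC=C(C)C)c1O[Si](C)(C)C(C)(C)C
F2 | step 11 | 1-[2,4,6-tris(tert-butyldimethylsilyloxy)phenyl]ethanone | CC(=O)c1c(O[Si](C)(C)C(C)(C)C)cc(O[Si](C)(C)C(C)(C)C)cc1O[Si](C)(C)C(C)(C)C
F3 | step 11 | 3-[2,4-bis(tert-butyldimethylsilyloxy)-3,5-diprenylphenyl]-3-hydroxy-1-[2,4,6-tris(tert-butyldimethylsilyloxy)phenyl]propan-1-one (racemic) | CC(C)=CCc1cc(C(O)CC(=O)c2c(O[Si](C)(C)C(C)(C)C)cc(O[Si](C)(C)C(C)(C)C)cc2O[Si](C)(C)C(C)(C)C)c(O[Si](C)(C)C(C)(C)C)c(CC=C(C)C)c1O[Si](C)(C)C(C)(C)C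
F4 | step 11 | (E)-3-[2,4-bis(tert-butyldimethylsilyloxy)-3,5-diprenylphenyl]-1-[2,4,6-tris(tert-butyldimethylsilyloxy)phenyl]prop-2-en-1-one | CC(C)=CCc1cc(/C=C/C(=O)c2c(O[Si](C)(C)C(C)(C)C)cc(O[Si](C)(C)C(C)(C)C)cc2O[Si](C)(C)C(C)(C)C)c(O[Si](C)(C)C(C)(C)C)c(CC=C(C)C)c1O[Si](C)(C)C(C)(C)C
F5 | step 11 | (αR,βS)-trans-epoxide of F4 | O=C(c1c(O[Si](C)(C)C(C)(C)C)cc(O[Si](C)(C)C(C)(C)C)cc1O[Si](C)(C)C(C)(C)C)[C@@H]1O[C@H]1c1cc(CC=C(C)C)c(O[Si](C)(C)C(C)(C)C)c(CC=C(C)C)c1O[Si](C)(C)C(C)(C)C
F6 | step 9 | 1-{[2,4-bis(tert-butyldimethylsilyloxy)-3,5-diprenylphenyl](methoxy)methyl}-2-(pyridin-2-yl)pyridinium trifluoromethanesulfonate (racemic) | COC(c1cc(CC=C(C)C)c(O[Si](C)(C)C(C)(C)C)c(CC=C(C)C)c1O[Si](C)(C)C(C)(C)C)[n+]1ccccc1-c1ccccn1.[O-]S(=O)(=O)C(F)(F)F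
F7 | step 10 | all-TBS analogue of 18: (Z)-1,2-bis(tert-butyldimethylsilyloxy)ethene with the acetal-bearing ring A aryl group at C1 (racemic at the acetal carbon) | CC(C)=CCc1cc(C(OC)Oc2cc(O[Si](C)(C)C(C)(C)C)cc(O[Si](C)(C)C(C)(C)C)c2/C(O[Si](C)(C)C(C)(C)C)=C/O[Si](C)(C)C(C)(C)C)c(O[Si](C)(C)C(C)(C)C)c(CC=C(C)C)c1O[Si](C)(C)C(C)(C)C
F8 | step 8 | 3,5-diallyl-2,4-bis(tert-butyldimethylsilyloxy)benzaldehyde dimethyl acetal | COC(OC)c1cc(CC=C)c(O[Si](C)(C)C(C)(C)C)c(CC=C)c1O[Si](C)(C)C(C)(C)C
F9 | step 12 | (2R,3R)-3-O-(tert-butyldimethylsilyl) Cathayanon I | CC(C)=CCc1cc([C@H]2Oc3cc(O)cc(O)c3C(=O)[C@@H]2O[Si](C)(C)C(C)(C)C)c(O)c(CC=C(C)C)c1O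
A1 | alternative 1 | 7-O-(triisopropylsilyl) Cathayanon I, (2R,3R) | CC(C)=CCc1cc([C@H]2Oc3cc(O[Si](C(C)C)(C(C)C)C(C)C)cc(O)c3C(=O)[C@@H]2O)c(O)c(CC=C(C)C)c1O
A2 | alternative 1 | (2R,3R)-2-[2,4-bis(1,1-dimethylallyloxy)phenyl]-3,5-dihydroxy-7-(triisopropylsilyloxy)chroman-4-one | C=CC(C)(C)Oc1ccc([C@H]2Oc3cc(O[Si](C(C)C)(C(C)C)C(C)C)cc(O)c3C(=O)[C@@H]2O)c(OC(C)(C)C=C)c1
A3 | alternative 2 | trans-2,2-dimethyl-1,3-dioxolane with the 2,4,6-trihydroxybenzoyl group at C4 and the 2,4-bis(methoxymethoxy)-3,5-diprenylphenyl group at C5 (configuration as in the SMILES) | CC(C)=CCc1cc([C@@H]2OC(C)(C)O[C@H]2C(=O)c3c(O)cc(O)cc3O)c(OCOC)c(CC=C(C)C)c1OCOC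
A4 | alternative 2 | methyl 3,5,7-trioxoheptanoate carrying at C7 the same trans-dioxolane with the protected ring B (configuration as in the SMILES) | CC(C)=CCc1cc([C@@H]2OC(C)(C)O[C@H]2C(=O)CC(=O)CC(=O)CC(=O)OC)c(OCOC)c(CC=C(C)C)c1OCOC
A5 | alternative 3 | 2,3-trans-2,4-cis-3-(benzyldimethylsilyl)-4-methoxy-5,7,2',4'-tetrakis(methoxymethoxy)-3',5'-diprenylflavan (configuration as in the SMILES) | CC(C)=CCc1cc([C@H]2Oc3cc(OCOC)cc(OCOC)c3[C@@H](OC)[C@@H]2[Si](C)(C)Cc4ccccc4)c(OCOC)c(CC=C(C)C)c1OCOC
A6 | alternative 3 | 2-hydroxy-4,6-bis(methoxymethoxy)benzaldehyde dimethyl acetal | COCOc1cc(O)c(C(OC)OC)c(OCOC)c1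
A7 | alternative 3 | benzyl{(E)-2-[2,4-bis(methoxymethoxy)-3,5-diprenylphenyl]ethenyl}dimethylsilane | CC(C)=CCc1cc(/C=C/[Si](C)(C)Cc2ccccc2)c(OCOC)c(CC=C(C)C)c1OCOC
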